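The meeting opened on the easy step, that G adds to X to give J, and the chair laid out the flasks and the readings.

| setting | Friday's | Thursday's | Sunday's | blue | violet | teal | ochre |
|---|---|---|---|---|---|---|---|
| X | 8.8 mM | 120 mM | 47 mM | 47 mM | 100 mM | 200 mM | 12 mM |
| G | 3 equiv | 3 equiv | 3.9 equiv | 3.00 equiv | 9.00 equiv | 2.00 equiv | 2.00 equiv |
| remark | run made earlier | run made earlier | run made earlier |  |  |  |  |
| time |  |  |  | 3.0 min | 3.0 min | 3.0 min | 3.0 min |

| run | time / s | J / % | X / % |
|---|---|---|---|
| Friday's | 10.0 | 1.1 | 99.2 |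
| Friday's | 15.0 | 0 | 99.5 |
| Friday's | 25.0 | 0.9 | 100.8 |
| Friday's | 40.0 | 2.5 | 98.4 |
| Friday's | 50.0 | 1.7 | 98.9 |
| Friday's | 80.0 | 2.6 | 94.9 |
| Friday's | 90.0 | 4.3 | 95.3 |
| Thursday's | 10.0 | 7.5 | 93.1 |
| Thursday's | 15.0 | 9.7 | 91.2 |
| Thursday's | 25.0 | 13.6 | 83.4 |
| Thursday's | 40.0 | 16.0 | 76.2 |
| Thursday's | 50.0 | 19.0 | 72.3 |
| Thursday's | 80.0 | 18.7 | 57.0 |
| Thursday's | 90.0 | 18.4 | 55.8 |
| Sunday's | 20.0 | 4.6 | 93.7 |
| Sunday's | 40.0 | 10.5 | 87.3 |
| Sunday's | 50.0 | 13.0 | 82.9 |
| Sunday's | 80.0 | 17.2 | 75.5 |
| Sunday's | 90.0 | 18.6 | 73.1 |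

(standard deviation of a reading: 1 percentage point)

- the numbers in the tables scatter with a standard deviation of 1 percentage point

1. the flasks by amount of J, in percent of the X charged, highest first, at 3.0 min (blue / violet / teal / ochre)
2. the amount of J, in percent of the X charged of the flask you put first, at 3.0 min
3. the amount of J, in percent of the X charged of the flask you put last, at 3.0 min

The bench chemist pointed out that J does not stay: in Thursday's run [X] and [J] together come to 74.2 % of the charge at 90.0 s, which she read as G taking J on to something unmeasured. The kineticist proposed leaving the clock out. If both losses are first order in [G], she argued, dividing the rate of change of [J] by that of [X] removes [G] and time, leaving d[J]/d[X] = s[J]/[X] − 1, so at the peak of J the ratio [X]/[J] equals s. Thursday's [J] reads 19.0 %, 18.7 % and 18.4 % from 50.0 s to 90.0 s, flat within the scatter, and the reading at 80.0 s gave 3.05 for s, the selectivity factor, the number of times faster G takes J than X at equal concentrations. Integrated, with x the fraction of X left, this gives J = (x − x^s)/(s − 1) of the charge, peaking at 19.0 % where x is 58.0 %. The bench chemist tried it on Sunday's last reading, [X] 73.1 %, and got 16.9 % against 18.6 % read, which the meeting let pass at a scatter of 1 point on each reading.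

The clock then entered once. From that same reading the kineticist took 0.0190 M⁻¹ s⁻¹ for X + G, and with [G] held at its charge she put x at 61.8 % in blue, 25.5 % in teal, 92.1 % in ochre and 4.61 % in violet. The curve then gave J of 18.9 %, 11.7 %, 6.96 % and 2.25 %, in that same order of flasks. The chair objected that, at one G per step, this reckoning spends 68.7 % of teal's G against 19.2 % of blue's, so teal's x is set too low; the kineticist then took [G] at its charge less half of that spending, which put x at 40.7 % and J at 16.7 % in teal, and x at 64.7 % and J at 18.6 % in blue, and the meeting committed to blue, teal, ochre, violet.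

The forecast, holding that “J versus X falls on one curve for all runs”, gave blue > teal > ochre > violet, with 19.3 % and 3.2 %, both above ours; the flasks gave blue > teal > ochre > violet, with 19.0 % in blue and 2.98 % in violet.

    X + G → J (k = 0.0207 M⁻¹ s⁻¹)
    G + E ⇌ Z (K = 1.60 M⁻¹, k = 0.0135 M⁻¹ s⁻¹)
    G + J → E (k = 0.0625 M⁻¹ s⁻¹)

In blue, X + G → J ran ahead of G + J → E, with J made, each step taken net, 1.94 times as fast as it was used up at 1.24 min and 1.09 times at 3.00 min, when X stood at 62.2 % and the curve through s gave 18.9 % against J at 19.0 %. Teal's G fell to 42 % of its charge while its X came down to 37 %, not to the 25.5 % reckoned at full G, and there the same curve gives 15.7 % against 16.0 %; in the neighbour of blue with 190 mM of X, X stood at 23.5 %, where the curve gives 10.9 % and J was 11.0 %.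

The numbers in the tables were generated by integration on assumed constants, noise included.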